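(The data were generated by integration on assumed constants, and the scatter is random.)

At 15 min, the end of each flask, you want a quick number for Q, and your hunch is that Q simply follows the Z charged. I think that is sound while L stays near its charge, so I would freeze L there and ask how much Z is still present.

common to all: L 0.50 M
- violet: Z 0.017 M; run made earlier
- teal: Z 1.7 M; run made earlier
- beta: Z 0.0150 M; time 15 min
- zeta: Z 0.0400 M; time 15 min
- gamma: Z 0.120 M; time 15 min
- eta: Z 0.400 M; time 15 min
- delta: Z 1.20 M; time 15 min

- violet (time / min: Q / %, L / %): 2.50: 1.7, 98.2; 5.00: 1.6, 97.3; 8.00: 2.3, 99.9; 10.0: 3.4, 97.0; 12.0: 3.9, 95.8; 15.0: 2.6, 98.5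
- teal (time / min: Q / %, L / %): 1.33: 39.8, 45.9; 2.00: 46.5, 31.8; 3.00: 43.1, 19.2; 5.00: 35.2, 7.6; 10.0: 24.5, 0.7; 15.0: 16.8, 2.1

(each reading ± 1 percentage point)

- the numbers in the tables scatter with a standard deviation of 1 percentage point
- "hardly changes" means that all values lie within two and a half points (for a concentration: within two and a half percent of the largest)

- amount of Q at the end, in percent of the L charged for beta, zeta, gamma, eta, delta, in this order
- the shape of the row from first to last (falls, then rises / falls all the way / rises all the way / rises, then falls / hardly changes)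

Teal gives the rate. Its L reads 45.9 % at 1.33 min, and if you take Z over that stretch as its charge less half of what L lost, the reading gives k = 0.374 L mol⁻¹ min⁻¹. With L frozen, Z decays pseudo-first-order at k times the L charge, so the part of Z's own charge still present at 15 min is 6.04 %; call this the left share. With L frozen it does not depend on the Z charged. If I count one Q for each Z spent, Q as a fraction of the L charged is the spent part of Z times the ratio of the Z charge to the L charge. Violet tests this, since its readings took no part in finding k: the rule gives 3.19 %, and its last reading is 2.6 %, with a scatter of 1 percentage point.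

My reckoning gives 2.82 % for beta, 7.52 % for zeta and 22.5 % for gamma. Gamma's Z is 24.0 % of the L charge, more than beta's 3.00 %, so L sags there and I take my gamma figure as high. Eta and delta, at 80.0 % and 240 %, are past the freeze, and I give them no figure. Still, teal's Q reads 46.5 % at 2.00 min and 16.8 % at 15.0 min, so I expect the row to turn. The forecast gives 2.8 %, 7.4 %, 21 %, 55 % and 37 %, with the shape rises, then falls, holding that “Q is stable when Z is scarce”. Its gamma stands below mine.

The flasks give 2.78 %, 7.12 %, 18.8 %, 40.7 % and 30.1 %, and the shape is rises, then falls.

    Q + X → G (k = 0.0423 L mol⁻¹ min⁻¹)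
    Z + Q ⇌ J + X (K = 2.53, k = 0.271 L mol⁻¹ min⁻¹)
    D ⇌ X, rate k3*(cs3 - [X]) while solid is left; crystals form when [X] > cs3 (solubility = 0.490 M, k = 10.9 min⁻¹)
    L + Z → Q + X (k = 0.405 L mol⁻¹ min⁻¹)

The forecast and the flask part in eta by 14 points, and at 15.0 min eta holds J at 12.2 %. The left share gives beta 2.82 % of Q, against the 2.78 % it shows. Against the left share of 6.04 %, the Z left of its own charge at 15.0 min stands at 4.9 % in beta, 6.0 % in gamma and 12 % in eta.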